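Ochre's substrate falls with a first-order constant of 0.0134 h⁻¹ up to its first reading and 0.0123 h⁻¹ up to its last, so that constant is nearly steady.

common to all: substrate 0.10 M
- violet: free catalyst 0.039 mol%; temperature −25 °C; run made earlier
- ochre: free catalyst 0.07 mol%; temperature −3 °C; run made earlier
- alder: free catalyst 0.1 mol%; at 5 °C until 10 h, from then on at −35 °C; time 50 h
- elm: free catalyst 0.05 mol%; at 5 °C throughout; time 50 h

- violet (time / h: target / %, substrate / %): 20.0: 1.1, 99.1; 40.0: 3.4, 96.6; 72.0: 5.3, 94.6; 120: 9.1, 91.4; 192: 12.8, 86.3
- ochre (time / h: target / %, substrate / %): 4.00: 5.9, 94.8; 12.0: 14.5, 85.3; 25.0: 25.7, 72.2; 40.0: 34.3, 60.5; 48.0: 38.3, 55.4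

(scatter of a reading: 0.3 percentage points)

1. which one finishes higher in amount of target, in percent of the substrate charged ("neither" within 2 percentage points) (alder / elm / neither)
2. amount of target at the end, in percent of the substrate charged, alder
3. amount of target at the end, in percent of the substrate charged, elm

Two chemists dispute alder and elm. The first freezes that constant. She treats each flask as a pseudo-first-order decay of substrate, with a constant proportional to the catalyst loading. Violet gives 7.67 × 10⁻⁴ h⁻¹. Set against ochre, loading for loading, the two runs give an activation energy of 55.5 kJ mol⁻¹.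

From these she builds the dose: the constant times the hours, summed over the stages, so that c(substrate) over its charged value is exp(−dose). Alder's warm stage gives 0.358. Its cold stage gives 0.0254, far less. Alder's dose is 0.383. Elm's is 0.894, which is 2.33 times as much. So she expects 68.2 % of the substrate left in alder and 40.9 % in elm.

The second chemist counts losses instead. At ochre's last reading, 6.30 % of the substrate stands in neither column. Elm stays warm, while alder goes cold at 10 h with twice the loading. He holds that the cold keeps alder's target, so alder wins.

She answers with ochre's gap, which is 14.1 % of the substrate consumed there. With that share, her own reckoning gives alder 27.3 % and elm 50.8 %. The forecast takes her side with a lower elm: elm, alder 29 %, elm 43 %. Of alder it says, “The cold stage nearly freezes everything”.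

The flask gives elm: alder 29.6 %, elm 39.3 %.

    substrate + free catalyst ⇌ catalyst intermediate (K = 7.40 M⁻¹, k = 0.120 M⁻¹ s⁻¹, Ea = 59.0 kJ mol⁻¹, ΔH = −48.0 kJ mol⁻¹)
    substrate + target → side product (k = 3.50 × 10⁻⁵ M⁻¹ s⁻¹, Ea = 81.0 kJ mol⁻¹)
    catalyst intermediate ⇌ free catalyst + target (K = 0.250 M, k = 3.20 s⁻¹, Ea = 68.0 kJ mol⁻¹, ΔH = 11.0 kJ mol⁻¹)
    (constants at 5 °C)

The dose came close on substrate: 68.2 % against 67.2 % in alder, and 40.9 % against 41 % in elm. The share did not carry over: elm ends with 19.6 % of side product, where ochre's share gave 8.33 %. The second chemist's order holds for long standing: with each flask left as it is until 500 h, alder has 41.3 % of target and elm 17.2 %. Take alder with 0.04 mol% of free catalyst. Its dose scales to 0.153, which leaves 85.8 % of the substrate. That flask ends with 83.8 % of substrate and 14.5 % of target.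

Readings and results were generated by integration on assumed constants, noise included.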